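Which flask ends with the most product?

all flasks: starting material 20 mM; partner 14.0 mM; free catalyst 100 µM; second catalyst 100 µM; time 3.0 min

|  | remark | temperature |
|---|---|---|
| north-west | at 110 °C until 1.5 min, from then on at 60 °C |  |
| south-west |  | 60 °C |
| south |  | 85 °C |
| north-east |  | 110 °C |

    partner + catalyst intermediate ⇌ second catalyst + product (K1 = 3.2, k1 = 520 L mol⁻¹ s⁻¹, Ea1 = 39.0 kJ mol⁻¹, ΔH1 = −36.0 kJ mol⁻¹)
    starting material + free catalyst → free catalyst + open intermediate (k2 = 4000 L mol⁻¹ s⁻¹, Ea2 = 13.0 kJ mol⁻¹)
    2 free catalyst ⇌ resting dimer, settled at all times (K3 = 29000 L mol⁻¹, ΔH3 = 19.0 kJ mol⁻¹)
    second catalyst + open intermediate ⇌ catalyst intermediate (K4 = 210 L mol⁻¹, k4 = 240 L mol⁻¹ s⁻¹, Ea4 = 52.0 kJ mol⁻¹, ΔH4 = 36.0 kJ mol⁻¹)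
    (constants at 60 °C)

- a doubled species enters its step squared and goes two at a time
- at 60 °C the constants are as listed, elsewhere as the activation energies and enthalpies make them

- which flask leads in amount of product, in percent of the starting material charged ("all alike" within 1.5 percentage points) (north-west / south-west / south / north-east / all alike)
- how much product is there at the end, in percent of the starting material charged: north-west
- how much product is there at the end, in percent of the starting material charged: south-west
- how much product is there at the end, in percent of the starting material charged: south
- how much product is there at the end, in percent of the starting material charged: north-east

Both ways below start by opening the starting material. Balance with the resting dimer leaves 33.8 µM of free catalyst at 60 °C, which gives the opening a half-life of 5.13 s, far shorter than 3.0 min. So open intermediate soon stands in place of the starting material, and the question becomes how much of it meets partner.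

The first way counts charges. Partner is the smaller charge, the limiting reagent on paper, so a one-way scheme gives 70.0% product.

The second way adds the two reversible steps. Binding to second catalyst followed by handover to partner nets open intermediate + partner ⇌ product, with the second catalyst returned. The through constant is the product of their constants, 672 L mol⁻¹. Their enthalpies sum to 0 kJ mol⁻¹, so this constant does not shift with temperature. With x as the product formed, x equals the constant times (starting charge − x) times (partner charge − x). That quadratic gives 59.2%.

The two ways part, and the count is the one that cheats: it takes partner to zero with product present, and the balance cannot hold there. The ceiling, the share of charged starting material standing as product when the through balance is met, is the number to trust.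

A ceiling still has to be reached. South-west is the slow case, since going from it to 110 °C speeds binding by a factor of 12 and handover by 6.3. Replacing the curves by their means gives 14.1 mM of open intermediate and 8.08 mM of partner. One forward round of second catalyst then takes 0.534 s, and filling to the ceiling takes 1.05 min, about a third of the time given. That mean leaves out the back steps, which grow towards the ceiling, so this fill time is an estimate that reads short. This reckoning commits to the ceiling in north-west, south and north-east, and to south-west somewhat under it, by an amount the mean cannot tell.

The forecast gave 59.1% for north-west, 58.1% for south-west, 59.1% for south and 59.1% for north-east, so all alike, holding that “every flask essentially reaches that cap” with the coldest a point short. Its top value lies just under the ceiling reckoned here, and it put a figure on the south-west shortfall where this reckoning did not.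

The simulation gives 59.1% for north-west, 58.1% for south-west, 59.1% for south and 59.1% for north-east: all alike. In south-west the handover, taken by itself and both ways together, relaxes with a half-life of 0.219 s at the end, much shorter than 3.0 min, while half of its turnover up to the end was done by 0.604 min. Left for 30.0 min, south-west reads 59.1%, beside the ceiling of 59.2%. A flask like south-west with 3.5 mM of partner has a ceiling of 16.1%, and it ends with 16.1% product and 83.6% open intermediate.

(The constants were drawn at random within sensible limits; the result is computed.)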